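The runs stem from a simulated flask from invented constants; the scatter is artificial.

60.0% is the number I start from: the reagent charged as a fraction of the solid substrate charged, which I call the reagent ceiling, since one reagent goes into each target and reagent is the limiting reagent in the flask.

| flask | solid substrate | reagent | remark | time |
|---|---|---|---|---|
| violet | 1 mM | 0.40 mM | run made earlier |  |
| teal | 1 mM | 0.90 mM | run made earlier |  |
| flask | 1.0 mM | 0.600 mM |  | 20 min |

| run | time / min | target / % |
|---|---|---|
| violet | 3.00 | 37.3 |
| violet | 8.00 | 39.1 |
| violet | 15.0 | 39.6 |
| violet | 25.0 | 40.3 |
| teal | 3.00 | 56.2 |
| teal | 8.00 | 90.7 |
| teal | 15.0 | 89.6 |
| teal | 25.0 | 90.9 |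

(readings scatter by 0.5 percentage points)

- as a solid, counted per litre of solution: solid substrate
- what was read earlier has a scatter of 0.5 percentage points, one standard deviation
- steps thought possible: starting material + reagent -> target; starting material -> side product; solid substrate <-> starting material
- at the start none of the solid substrate is in solution

- delta: doubling the dissolution coefficient of the solid substrate, all else as stated
- gamma: doubling the solubility of the solid substrate, all else as stated
- alpha: doubling the amount of reagent, all else as stated

- the target standing at 20 min, as a percentage of the solid substrate charged
- the change that raises the amount of target at 20 min, in percent of the solid substrate charged most ("none" if none brings more than 2 percentage points) (delta / gamma / alpha / none)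
- amount of target at 20 min, in percent of the solid substrate charged, after delta

The solid substrate dissolves to starting material, which either takes up reagent to give target or turns into side product. The last reading of the violet run is 40.3% against a ceiling of 40.0%, that of the teal run 90.9% against 90.0%, and both differ from their ceilings by no more than about two scatters.

So I draw the curve of the flask. The teal run reads 56.2% at 3.00 min, so its mean slope over those minutes is about 0.187 min⁻¹ of the charge, and I take that reading as the opening slope of the flask. Carried straight to the ceiling, that line has its knee at 3.20 min.

Now I go round once more. The same line puts the violet knee at 2.14 min, yet violet still reads 37.3% at 3.00 min, short of its ceiling, so a real knee is rounded. Even so, 20 min comes later than my knee by 16.8 min, and past the knee violet goes from 39.1% at 8.00 min to 40.3% at 25.0 min. I therefore commit to the ceiling as the level. I expect delta and gamma to steepen the slope and leave the ceiling where it is, while alpha raises it to 120%, above the charge, so the solid substrate then bounds target.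

The forecast gives 60%, alpha as best, and 60% after delta. It says “consumption should finish in about 4–6 min”, where my line says 3.20 min, but the level is the same.

The flask gives 60.0%, the ceiling of 60.0%, and 60.0% after delta, while alpha adds 38 percentage points.

    starting material + reagent → target (k = 200 M⁻¹ s⁻¹)
    starting material → side product (k = 0.00200 s⁻¹)
    solid substrate ⇌ starting material, rate k3*(cs3 - [starting material]) while solid is left; crystals form when [starting material] > cs3 (solubility = 0.440 mM, k = 0.00830 s⁻¹)

Target stands at 34.2% at 2.00 min and at 59.7% by 5.00 min. The neighbour with 0.15 mM of reagent has a ceiling of 15.0% and ends at 15.0%, with 67.9% as side product.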